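## The problem

The target is a dimeric diarylheptanoid built on a 2,3,4,6-tetrasubstituted tetrahydropyran (O1, C2–C6). C2 carries a 4-hydroxyphenyl group, C3 a branched side chain that starts at C1', C4 an acylphloroglucinol (ring A, the A ring of a 4-hydroxychalcone) and C6 a 2-(4-hydroxyphenyl)ethyl group. The hardest connection is the bond from the secondary carbon C4 to an aromatic carbon flanked by two oxygen-bearing carbons, next to C3, whose substituent C1' is both benzylic and allylic. There are six stereocentres. C2 (S), C3 (R), C4 (R) and C6 (S) are all equatorial, so C6 can anchor the ring: C2 and C3 can be set from it under thermodynamic control while C4 is a carbonyl carbon, and C4 can then be set from C3. C1' (S) and the remote carbinol (S) lie outside the ring and need reagent control. The free phenols, the 2'-hydroxychalcone (a Michael acceptor that can close to a flavanone), the C2–O1 bond (benzylic to a 4-hydroxyphenyl ring) and the (E)-alkene rule out hydrogenation, hydrogenolysis and strong acid late in the synthesis. Ring A has the oxygenation pattern of a folded tetraketide: going round from the carbon bonded to C4 one meets C–OH, CH, C–OMe, the acyl-bearing carbon and C–OH. Read as a chain this is ester carbonyl, α-carbon (bonded to C4), ketone, CH, enol ether carbon, CH2 and acetyl, so the ring can be closed last by a Claisen condensation between the CH2 carbon and the ester carbonyl.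

## Retrosynthesis

**29 to 28 to 27 + 10.** The last bond made is the Cα=Cβ bond of the chalcone, cut to methyl ketone 27 and aldehyde 10; one acid step then removes the six protecting groups of 28 to give 29. Carrying the enone through the synthesis instead would expose a Michael acceptor and a flavanone-prone 2'-hydroxychalcone to every basic and reducing step. 27 is simpler by one aryl group and the enone. The forward condensation must work on an acetophenone with two free phenols, and the deprotection must leave the chalcone open.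

**27 to 26 (key cut).** The ring A bond between the acetyl-bearing carbon and the adjacent phenolic carbon is cut. The neighbouring cut at the C4–aryl bond would need a di-ortho-substituted arene to be joined to a hindered secondary carbon and would leave acylation and methylation of ring A to arene regiochemistry. An aldol-type fold of the same chain would give a resorcinol, not a phloroglucinol. The Claisen cut replaces the arene by a linear chain on an ester α-carbon, so the problem becomes enolate chemistry on ester 19. The methoxy group is carried as the methyl enol ether of the middle carbonyl, which fixes its position and blocks other folds. The forward step needs the (E)-enol ether, which holds the chain ketone cis to the CH2 group, and it needs the CH2 carbanion to attack the ester rather than take either aldol path.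

**26 to 25 to 19 + 23 (through 24).** The bond between the ester α-carbon and the chain ketone is cut (crossed Claisen acylation of the enolate of 19 by acyl imidazole 24, made from acid 23). The acetyl group must be masked during this step because its CH2 would quench the enolate. A dimethyl ketal is chosen because it is the only acetal in 25 that weak acid removes. Acid 23 comes from ester 22, made from silyl dienol ether 21 (from commercial ester 20) by a vinylogous Mukaiyama reaction with an orthoester. This route fixes the (E)-geometry because 20 already has it and the thermodynamics favour it.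

**19 to 18 + 5.** The (E)-alkene of the side chain is cut by cross-metathesis into the vinyl group of 18 and homoallylic silyl ether 5. An olefination from a C1' aldehyde would pass through an epimerisable α-aryl aldehyde. The cut removes the remote stereocentre and a third of the mass from the main line. The carbinol is protected as a silyl ether, not a sixth MOM group, so that no alkyl MOM acetal has to be cleaved at the end.

**18 to 17 to 16.** The C4–CH2 bond is traced to the ketone of 16 through enoate 17 (Horner–Wadsworth–Emmons, then conjugate reduction). The ketone is kept to this point because it makes C2 and C3 epimerisable. The reduction must be chemoselective (vinyl group present) and must deliver hydrogen to C4 from the axial side.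

**16 to 15 to 11 + 14.** The C3–C1' bond is cut next to the ester-activated C3 of β-keto ester 11; the ester directs the alkylation to C3 and is then removed from 15. An iridium-catalysed branched allylation with cinnamyl carbonate 14 sets C1' by the ligand alone. The accompanying C3 configuration is irrelevant because decarboxylation erases it. 14 comes from 10 through 12 and 13, and 10 from 9.

**11 to 8 + 10.** The C2–C3 and O1–C2 bonds are cut (Maitland–Japp-type Knoevenagel and oxa-Michael sequence). A Prins closure would need an acid-labile electron-rich benzylic cation and would not give the C4 ketone directly. The forward step is reversible, so C6 of 8 dictates C2 and C3.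

**8 to 3 + 6; 5 to 4 to 3; 3 to 2 to 1.** Both carbinol centres have the same sense and the same neighbours, so both are made from aldehyde 3 with the same (R)-BINOL titanium catalyst: a vinylogous aldol with diene 6 (through 7) gives 8, and an allylation gives 4, silylated to 5. Aldehyde 3 comes from commercial ester 1 through 2.

## Roads not taken

**Alternative 1:** The cut is the C3–C4 bond, made while ring A acts as an ortho-quinone methide and the future C2 is held as a lactone carbonyl. Fluoride would unveil the quinone methide from benzylic acetate A2, a carbene catalyst would turn acyl imidazole A3 into an azolium enolate, and Michael addition followed by lactonisation would give the cis-3,4-disubstituted dihydrocoumarin A1. Cis in A1 corresponds to the required 3,4-trans relation in the tetrahydropyran, because ring member and substituent at C4 change roles when the lactone is later moved to the C6 oxygen.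
- Merits: ring A is bought, not built; the halves are of similar size; C3 and C4 are set by a catalyst; the two ortho oxygens of ring A are differentiated for free.
- Weak points: alkyl-substituted quinone methides such as the one from A2 are short-lived and tautomerise to styrenes. The enolate from A3 is branched next to the reacting carbon, and the catalyst must overrule two existing centres. After the annulation the lactone must be moved to O1, arylated at C2 and reduced before the ring exists, and the acetyl group and chalcone must still be added to a hindered arene.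
- Comparison: this road controls the C3–C4 relation better than the conjugate reduction of step 14 and is more convergent. The chosen plan sets against it that C2 and C3 come from ring thermodynamics without a multi-step relay, and that the acyl and methoxy groups of ring A need no regioselective arene chemistry.

**Alternative 2:** The cut is the C5–C6 bond together with the C4–H bond. The α-acetoxy ether A5 would ionise with a Lewis acid to the O1=C6 oxocarbenium ion, the 1,1-disubstituted alkene carrying ring A would attack it, and Et3SiH would quench the tertiary benzylic C4 cation from the axial side to give the all-equatorial tetrahydropyran A4.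
- Merits: ring, C6 and C4 are set in one step with the known equatorial preference of Prins chairs; the cation is stabilised by the trioxygenated arene; the segment-coupling format avoids oxonia-Cope scrambling.
- Weak points: C2, C3 and C1' must already be present in A5 as an acyclic stereotriad. The alkene bearing a 2,6-disubstituted arene is twisted out of conjugation, so it is a poor nucleophile and gives a poorly stabilised cation. The C4 cation sits one bond from the vinyl group and the C1' aryl group, which could trap it. Five aryl silyl ethers must survive the Lewis acid. Ring A still needs acetylation (unambiguous, since its two free positions are equivalent) and the chain still needs the metathesis.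
- Comparison: this is probably the shortest way to the ring, and hydride delivery to a cation is better precedented for C4 than step 14. The chosen plan sets against it that it needs no acyclic stereotriad and runs no cationic step beside the vinyl group.

**Alternative 3:** The cuts are C3–C1' and O1–C2, made in one cascade that imitates the dimerisation of two diarylheptanoids. A chiral iridium catalyst with an acid promoter would ionise the racemic carbinol A8 to an allyl complex, C3 of the (E)-styrene A7 would attack its aryl-substituted terminus, and the resulting C2 benzylic cation would be captured by the C6 silyl ether oxygen to give A6.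
- Merits: two bonds and three stereocentres (C1', C3, C2) in one step from halves of similar size; enantioconvergent use of a racemic carbinol; catalyst control of C1' of the same kind as in step 11.
- Weak points: a 1,2-disubstituted styrene is a weak nucleophile for an intermolecular attack. C3 must be set relative to C4 in an open chain beside the bulky ring A. The C2 cation can lose a proton or be captured by a ring A oxygen to give a flavan. The acid promoter meets MOM ethers. A7 needs its own enantioselective synthesis of the C4/C6 pair, and acetylation of ring A, chain extension and the chalcone all remain.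
- Comparison: in step count this road could clearly beat the chosen one, and its C1' control is equal. The chosen plan sets against it that each ring-forming event is either thermodynamically funnelled (steps 7 and 12) or made irreversible by aromatisation (step 21), and that no cation is generated beside electron-rich arenes.

Key step: step 21

Assumption: the facial preferences of the (R)-BINOL titanium catalysts (steps 3 and 5) and of the (Ra,R,R)-phosphoramidite iridium catalyst (step 11) are assigned by analogy with simple aldehydes and cinnamyl carbonates; if a model compound shows the opposite sense, the mirror-image ligand is used and nothing else changes.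

Remark: β-dicarbonyl compounds 11, 25 and 26 will exist as keto–enol mixtures and are drawn as keto forms; 15, 25 and 26 are mixtures at one centre that is later destroyed, and that centre is left undefined.

Abbreviations: ArM = 4-(methoxymethoxy)phenyl; TBS = tert-butyldimethylsilyl; Q = (2S,3R,4R,6S)-2-ArM-6-(2-ArM-ethyl)-3-[(1S,2E,5S)-1,7-bis(ArM)-5-(TBS-oxy)hept-2-en-1-yl]tetrahydro-2H-pyran-4-yl; TBD = 1,5,7-triazabicyclo[4.4.0]dec-5-ene; PPTS = pyridinium 4-toluenesulfonate.

## Route

Step 1
Reactants: 1 methyl 3-(4-hydroxyphenyl)propanoate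
Product: 2 methyl 3-[4-(methoxymethoxy)phenyl]propanoate
Conditions: MeOCH2Cl, iPr2NEt, CH2Cl2, 0 °C to rt
Reagents that add atoms: chloromethyl methyl ether, COCCl
Why: O-alkylation of the phenol (MOM protection); the methyl ester is inert to the amine base.

Step 2
Reactants: 2 methyl 3-[4-(methoxymethoxy)phenyl]propanoate
Product: 3 3-[4-(methoxymethoxy)phenyl]propanal
Conditions: iBu2AlH (1.1 equiv), CH2Cl2, −78 °C; potassium sodium tartrate work-up
Reagents that add atoms: none
Why: Partial reduction of the ester; the aluminium hemiacetal is stable at −78 °C and releases the aldehyde only on work-up.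

Step 3
Reactants: 3 3-[4-(methoxymethoxy)phenyl]propanal
Product: 4 (3S)-1-[4-(methoxymethoxy)phenyl]hex-5-en-3-ol
Conditions: Ti(OiPr)4 (10 mol%), (R)-BINOL (20 mol%), 4 Å MS, CH2Cl2; Bu3SnCH2CH=CH2, −20 °C; aq. NaHCO3
Reagents that add atoms: allyltributylstannane, C=CC[Sn](CCCC)(CCCC)CCCC
Why: Keck asymmetric allylation; the (R)-BINOL titanium Lewis acid should expose the Re face of the aldehyde, which gives the (S) carbinol because the allyl CH2 outranks the arylethyl chain.

Step 4
Reactants: 4 (3S)-1-[4-(methoxymethoxy)phenyl]hex-5-en-3-ol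
Product: 5 tert-butyl{[(3S)-1-[4-(methoxymethoxy)phenyl]hex-5-en-3-yl]oxy}dimethylsilane
Conditions: tBuMe2SiCl, imidazole, DMF, rt
Reagents that add atoms: tert-butyldimethylsilyl chloride, CC(C)(C)[Si](C)(C)Cl
Why: Standard silylation of a secondary alcohol; the ether should survive the bases of steps 19, 21 and 22 and fall in the final acid step.

Step 5
Reactants: 3 3-[4-(methoxymethoxy)phenyl]propanal, 6 1-methoxy-1,3-bis(trimethylsilyloxy)buta-1,3-diene (Chan's diene)
Product: 8 methyl (5S)-5-hydroxy-7-[4-(methoxymethoxy)phenyl]-3-oxoheptanoate, via bis-silyl aldol adduct 7 (not isolated)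
Conditions: Ti(OiPr)4 (10 mol%), (R)-BINOL (10 mol%), 4 Å MS, THF, −78 °C to rt; then 10% aq. citric acid, THF, 0 °C
Reagents that add atoms: none
Why: Vinylogous Mukaiyama aldol addition of the diene at its terminal carbon, catalysed by the same (R)-BINOL titanium complex at the same Re face as in step 3, which should give the (S) carbinol that becomes C6; citric acid cleaves both silyl groups without touching the aryl MOM ether.

Step 6
Reactants: 9 4-hydroxybenzaldehyde
Product: 10 4-(methoxymethoxy)benzaldehyde
Conditions: MeOCH2Cl, iPr2NEt, CH2Cl2, 0 °C to rt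
Reagents that add atoms: chloromethyl methyl ether, COCCl
Why: MOM protection of the phenol; 10 serves three times (C2 aryl, C1' aryl, chalcone).

Step 7
Reactants: 8 methyl (5S)-5-hydroxy-7-[4-(methoxymethoxy)phenyl]-3-oxoheptanoate, 10 4-(methoxymethoxy)benzaldehyde
Product: 11 methyl (2S,3R,6S)-2-ArM-6-(2-ArM-ethyl)-4-oxotetrahydro-2H-pyran-3-carboxylate
Conditions: piperidine (20 mol%), AcOH (20 mol%), 4 Å MS, toluene, 50 °C
Reagents that add atoms: none
Why: Maitland–Japp-type sequence of Knoevenagel condensation and 6-endo-trig oxa-Michael addition of the C6 hydroxyl; the oxa-Michael step is reversible and C3 is enolisable, so the fixed C6 centre should funnel the mixture to the 2,6-cis, 2,3-trans (all-equatorial) isomer.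

Step 8
Reactants: 10 4-(methoxymethoxy)benzaldehyde
Product: 12 methyl (2E)-3-ArM-prop-2-enoate
Conditions: (MeO)2P(O)CH2CO2Me, NaH, THF, 0 °C to rt
Reagents that add atoms: trimethyl phosphonoacetate, COC(=O)CP(=O)(OC)OC
Why: Horner–Wadsworth–Emmons olefination of an aromatic aldehyde, (E)-selective.

Step 9
Reactants: 12 methyl (2E)-3-ArM-prop-2-enoate
Product: 13 (2E)-3-ArM-prop-2-en-1-ol
Conditions: iBu2AlH (2.2 equiv), CH2Cl2, −78 to 0 °C
Reagents that add atoms: none
Why: 1,2-Reduction of the enoate to the allylic alcohol; this hydride does not reduce the conjugated double bond.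

Step 10
Reactants: 13 (2E)-3-ArM-prop-2-en-1-ol
Product: 14 methyl (2E)-3-ArM-prop-2-en-1-yl carbonate
Conditions: ClCO2Me, pyridine, CH2Cl2, 0 °C
Reagents that add atoms: methyl chloroformate, COC(=O)Cl
Why: Acylation of the primary allylic alcohol gives the linear carbonate that iridium ionises; its methoxide by-product later serves as the base.

Step 11
Reactants: 11 methyl (2S,3R,6S)-2-ArM-6-(2-ArM-ethyl)-4-oxotetrahydro-2H-pyran-3-carboxylate, 14 methyl (2E)-3-ArM-prop-2-en-1-yl carbonate
Product: 15 methyl (2R,6S)-2-ArM-6-(2-ArM-ethyl)-3-[(1R)-1-ArM-prop-2-en-1-yl]-4-oxotetrahydro-2H-pyran-3-carboxylate (mixture at C3)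
Conditions: [Ir(cod)Cl]2 (2 mol%), (Ra,R,R)-O,O'-(1,1'-binaphthalene-2,2'-diyl) N,N-bis(1-phenylethyl)phosphoramidite (4 mol%), TBD (8 mol%), THF, rt
Reagents that add atoms: none
Why: Iridium-catalysed branched-selective allylic alkylation of a cyclic β-keto ester; the enolate attacks the aryl-substituted allyl terminus anti to the metal, so C1' is set by the ligand alone (its (R) label is the spatial arrangement of (S)-C1' in 16, the quaternary C3 merely outranking the aryl group), and the C3 configuration is erased in step 12.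

Step 12
Reactants: 15 methyl (2R,6S)-2-ArM-6-(2-ArM-ethyl)-3-[(1R)-1-ArM-prop-2-en-1-yl]-4-oxotetrahydro-2H-pyran-3-carboxylate
Product: 16 (2S,3R,6S)-2-ArM-6-(2-ArM-ethyl)-3-[(1S)-1-ArM-prop-2-en-1-yl]tetrahydro-4H-pyran-4-one
Conditions: LiCl, DMSO/H2O, 130 °C
Reagents that add atoms: none
Why: Krapcho dealkoxycarbonylation; chloride demethylates the β-keto ester and the carboxylate loses CO2, and the enolisable C3 should settle equatorial, trans to the C2 aryl group.

Step 13
Reactants: 16 (2S,3R,6S)-2-ArM-6-(2-ArM-ethyl)-3-[(1S)-1-ArM-prop-2-en-1-yl]tetrahydro-4H-pyran-4-one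
Product: 17 methyl 2-[(2S,3S,6S)-2-ArM-6-(2-ArM-ethyl)-3-[(1S)-1-ArM-prop-2-en-1-yl]tetrahydro-4H-pyran-4-ylidene]acetate (E/Z mixture)
Conditions: (MeO)2P(O)CH2CO2Me, NaH, THF, 0 to 65 °C
Reagents that add atoms: trimethyl phosphonoacetate, COC(=O)CP(=O)(OC)OC
Why: Horner–Wadsworth–Emmons olefination of the ketone; the alkene geometry is irrelevant because step 14 reduces it, and a slight excess of phosphonate over NaH limits deconjugation.

Step 14
Reactants: 17 methyl 2-[(2S,3S,6S)-2-ArM-6-(2-ArM-ethyl)-3-[(1S)-1-ArM-prop-2-en-1-yl]tetrahydro-4H-pyran-4-ylidene]acetate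
Product: 18 methyl 2-[(2S,3R,4S,6S)-2-ArM-6-(2-ArM-ethyl)-3-[(1S)-1-ArM-prop-2-en-1-yl]tetrahydro-2H-pyran-4-yl]acetate
Conditions: Mg turnings, MeOH, 0 °C to rt
Reagents that add atoms: none
Why: Dissolving-metal conjugate reduction of the α,β-unsaturated ester, which leaves the isolated vinyl group alone; C4 should be protonated from the axial side, as in metal–ammonia reductions of enones, placing the CH2CO2Me group equatorial and trans to the C3 substituent.

Step 15
Reactants: 18 methyl 2-[(2S,3R,4S,6S)-2-ArM-6-(2-ArM-ethyl)-3-[(1S)-1-ArM-prop-2-en-1-yl]tetrahydro-2H-pyran-4-yl]acetate, 5 tert-butyl{[(3S)-1-[4-(methoxymethoxy)phenyl]hex-5-en-3-yl]oxy}dimethylsilane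
Product: 19 methyl 2-[(2S,3R,4S,6S)-2-ArM-6-(2-ArM-ethyl)-3-[(1S,2E,5S)-1,7-bis(ArM)-5-(TBS-oxy)hept-2-en-1-yl]tetrahydro-2H-pyran-4-yl]acetate
Conditions: RuCl2(H2IMes)(=CH-C6H4-2-OiPr) (second-generation Hoveyda–Grubbs catalyst, 5 mol%), 5 (3 equiv), 1,4-benzoquinone (10 mol%), CH2Cl2, 40 °C
Reagents that add atoms: none
Why: Olefin cross-metathesis between the allylically branched vinyl group, which homodimerises slowly, and an excess of the unhindered homoallylic ether; the branched allylic carbon should favour the (E)-alkene and benzoquinone suppresses double-bond migration.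

Step 16
Reactants: 20 methyl (2E)-3-methoxybut-2-enoate
Product: 21 1,3-dimethoxy-1-(trimethylsilyloxy)buta-1,3-diene (Brassard's diene)
Conditions: LiN(iPr)2, THF, −78 °C; Me3SiCl
Reagents that add atoms: chlorotrimethylsilane, C[Si](C)(C)Cl
Why: γ-Deprotonation of the β-methoxy enoate and O-silylation of the dienolate.

Step 17
Reactants: 21 1,3-dimethoxy-1-(trimethylsilyloxy)buta-1,3-diene
Product: 22 methyl (2E)-3,5,5-trimethoxyhex-2-enoate
Conditions: MeC(OMe)3, Me3SiOTf (5 mol%), CH2Cl2, −78 °C; Et3N quench
Reagents that add atoms: trimethyl orthoacetate, CC(OC)(OC)OC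
Why: Vinylogous Mukaiyama reaction; the silyl triflate ionises the orthoester to a dimethoxycarbenium ion that the dienol ether attacks at its terminal carbon, and the (E)-β-methoxy enoate (ester carbonyl cis to the new CH2) is both the favoured geometry and the one step 21 needs.

Step 18
Reactants: 22 methyl (2E)-3,5,5-trimethoxyhex-2-enoate
Product: 23 (2E)-3,5,5-trimethoxyhex-2-enoic acid
Conditions: LiOH, THF/MeOH/H2O, 40 °C; then 1 M HCl to pH 5, 0 °C
Reagents that add atoms: lithium hydroxide, [Li+].[OH-]
Why: Saponification; ketal and enol ether are base-stable, and the acid is liberated cold at pH 5 and used at once so that the dimethyl ketal survives.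

Step 19
Reactants: 19 methyl 2-[(2S,3R,4S,6S)-2-ArM-6-(2-ArM-ethyl)-3-[(1S,2E,5S)-1,7-bis(ArM)-5-(TBS-oxy)hept-2-en-1-yl]tetrahydro-2H-pyran-4-yl]acetate, 23 (2E)-3,5,5-trimethoxyhex-2-enoic acid
Product: 25 methyl (4E)-5,7,7-trimethoxy-3-oxo-2-Q-oct-4-enoate (mixture at C2 of the chain), via acyl imidazole of the trimethoxyhexenoic acid 24 (not isolated)
Conditions: 23, 1,1'-carbonyldiimidazole, THF, rt; separately 19, LiN(SiMe3)2 (2.2 equiv), THF, −78 °C; combine, −78 to −30 °C; aq. NH4Cl
Reagents that add atoms: none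
Why: Crossed Claisen condensation, C-acylation of the lithium ester enolate by the acyl imidazole; the second equivalent of base takes up the more acidic β-keto ester as it forms, which prevents double acylation.

Step 20
Reactants: 25 methyl (4E)-5,7,7-trimethoxy-3-oxo-2-Q-oct-4-enoate
Product: 26 methyl (4E)-5-methoxy-3,7-dioxo-2-Q-oct-4-enoate
Conditions: PPTS (20 mol%), acetone/H2O (9:1), rt
Reagents that add atoms: water, O
Why: Acid-catalysed hydrolysis of the dimethyl ketal, which ionises far faster than the formaldehyde-derived MOM acetals or the vinylogous ester, so weak acid at room temperature should unmask only the methyl ketone.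

Step 21
Reactants: 26 methyl (4E)-5-methoxy-3,7-dioxo-2-Q-oct-4-enoate
Product: 27 1-(2,4-dihydroxy-6-methoxy-3-Q-phenyl)ethan-1-one
Conditions: NaOMe (5 equiv), MeOH, 0 to 55 °C; AcOH quench
Reagents that add atoms: none
Why: Proposed new method: NaOMe equilibrates the acidic sites of 26, and the anion at the CH2 between the acetyl carbonyl and the enol ether carbon (a vinylogous β-diketonate, held cis to the chain ketone by the (E)-enol ether) adds to the methyl ester carbonyl of the still neutral β-keto ester; loss of methoxide and enolisation of the two ring carbonyls give the aromatic ring. The closest known reaction type is the base-mediated Claisen cyclisation of 3,5,7-triketo esters to acylphloroglucinols, here with the middle carbonyl carried as its methyl enol ether and the ester α-carbon substituted. Ring A closes in the 6-exo-trig mode, by attack on an ester carbonyl that is exocyclic to the new ring. No stereocentre is formed, none of the six existing ones carries an acidic hydrogen, and the epimeric ester α-carbon becomes aromatic. The step needs Claisen closure to win over two aldol closures. Closure of the acetyl CH3 onto the chain ketone is disfavoured because that CH3 is several pKa units less acidic than the doubly activated CH2 and the chain ketone is a deactivated vinylogous ester carbonyl. Addition of the β-keto ester carbon to the acetyl group is disfavoured because that carbon bears the bulky C4 substituent, and its adduct is a hindered quaternary aldolate that cannot aromatise and reverts. Methoxide as base makes ester exchange and addition–elimination at the enol ether carbon degenerate, so the methoxy group, the two flanking phenols and the acetyl group arrive in place without arene substitution chemistry.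

Step 22
Reactants: 27 1-(2,4-dihydroxy-6-methoxy-3-Q-phenyl)ethan-1-one, 10 4-(methoxymethoxy)benzaldehyde
Product: 28 (2E)-1-(2,4-dihydroxy-6-methoxy-3-Q-phenyl)-3-ArM-prop-2-en-1-one
Conditions: KOH (50% aq.), EtOH, rt to 40 °C; AcOH to pH 6
Reagents that add atoms: none
Why: Claisen–Schmidt condensation of the acetophenone with a non-enolisable aldehyde, known for 2',4'-dihydroxyacetophenones in concentrated KOH; the phenoxide salt keeps the 2'-hydroxychalcone open and E1cB dehydration gives the (E)-enone.

Step 23
Reactants: 28 (2E)-1-(2,4-dihydroxy-6-methoxy-3-Q-phenyl)-3-ArM-prop-2-en-1-one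
Product: 29 target
Conditions: 3 M aq. HCl/MeOH (1:5), rt to 40 °C
Reagents that add atoms: none
Why: Acid-catalysed methanolysis of five aryl MOM acetals and the secondary silyl ether in one operation, as used for related polyhydroxychalcones; mild acid near room temperature is chosen to avoid chalcone–flavanone isomerisation and ionisation of the C2–O1 bond.

## Compound list

1 | methyl 3-(4-hydroxyphenyl)propanoate | COC(=O)CCc1ccc(O)cc1 | starting material
2 | methyl 3-[4-(methoxymethoxy)phenyl]propanoate | COC(=O)CCc1ccc(OCOC)cc1 | intermediate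
3 | 3-[4-(methoxymethoxy)phenyl]propanal | O=CCCc1ccc(OCOC)cc1 | intermediate
4 | (3S)-1-[4-(methoxymethoxy)phenyl]hex-5-en-3-ol | C=CC[C@@H](O)CCc1ccc(OCOC)cc1 | intermediate
5 | tert-butyl{[(3S)-1-[4-(methoxymethoxy)phenyl]hex-5-en-3-yl]oxy}dimethylsilane | C=CC[C@@H](O[Si](C)(C)C(C)(C)C)CCc1ccc(OCOC)cc1 | intermediate
6 | 1-methoxy-1,3-bis(trimethylsilyloxy)buta-1,3-diene (Chan's diene) | COC(O[Si](C)(C)C)=CC(=C)O[Si](C)(C)C | starting material
7 | methyl (5S)-7-[4-(methoxymethoxy)phenyl]-3,5-bis(trimethylsilyloxy)hept-2-enoate | COC(=O)C=C(O[Si](C)(C)C)C[C@@H](O[Si](C)(C)C)CCc1ccc(OCOC)cc1 | intermediate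
8 | methyl (5S)-5-hydroxy-7-[4-(methoxymethoxy)phenyl]-3-oxoheptanoate | COC(=O)CC(=O)C[C@@H](O)CCc1ccc(OCOC)cc1 | intermediate
9 | 4-hydroxybenzaldehyde | O=Cc1ccc(O)cc1 | starting material
10 | 4-(methoxymethoxy)benzaldehyde | COCOc1ccc(C=O)cc1 | intermediate
11 | methyl (2S,3R,6S)-2-[4-(methoxymethoxy)phenyl]-6-{2-[4-(methoxymethoxy)phenyl]ethyl}-4-oxotetrahydro-2H-pyran-3-carboxylate | O=C1C[C@H](CCc2ccc(OCOC)cc2)O[C@H](c2ccc(OCOC)cc2)[C@H]1C(=O)OC | intermediate
12 | methyl (2E)-3-[4-(methoxymethoxy)phenyl]prop-2-enoate | COC(=O)/C=C/c1ccc(OCOC)cc1 | intermediate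
13 | (2E)-3-[4-(methoxymethoxy)phenyl]prop-2-en-1-ol | OC/C=C/c1ccc(OCOC)cc1 | intermediate
14 | methyl (2E)-3-[4-(methoxymethoxy)phenyl]prop-2-en-1-yl carbonate | COC(=O)OC/C=C/c1ccc(OCOC)cc1 | intermediate
15 | methyl (2R,6S)-2-ArM-6-(2-ArM-ethyl)-3-[(1R)-1-ArM-prop-2-en-1-yl]-4-oxotetrahydro-2H-pyran-3-carboxylate (C3 epimers) | O=C1C[C@H](CCc2ccc(OCOC)cc2)O[C@H](c2ccc(OCOC)cc2)C1(C(=O)OC)[C@H](C=C)c1ccc(OCOC)cc1 | intermediate
16 | (2S,3R,6S)-2-ArM-6-(2-ArM-ethyl)-3-[(1S)-1-ArM-prop-2-en-1-yl]tetrahydro-4H-pyran-4-one | O=C1C[C@H](CCc2ccc(OCOC)cc2)O[C@H](c2ccc(OCOC)cc2)[C@H]1[C@H](C=C)c1ccc(OCOC)cc1 | intermediate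
17 | methyl 2-[(2S,3S,6S)-2-ArM-6-(2-ArM-ethyl)-3-[(1S)-1-ArM-prop-2-en-1-yl]tetrahydro-4H-pyran-4-ylidene]acetate (E/Z mixture) | COC(=O)C=C1C[C@H](CCc2ccc(OCOC)cc2)O[C@H](c2ccc(OCOC)cc2)[C@H]1[C@H](C=C)c1ccc(OCOC)cc1 | intermediate
18 | methyl 2-[(2S,3R,4S,6S)-2-ArM-6-(2-ArM-ethyl)-3-[(1S)-1-ArM-prop-2-en-1-yl]tetrahydro-2H-pyran-4-yl]acetate | COC(=O)C[C@@H]1C[C@H](CCc2ccc(OCOC)cc2)O[C@H](c2ccc(OCOC)cc2)[C@H]1[C@H](C=C)c1ccc(OCOC)cc1 | intermediate
19 | methyl 2-[(2S,3R,4S,6S)-2-ArM-6-(2-ArM-ethyl)-3-[(1S,2E,5S)-1,7-bis(ArM)-5-(tert-butyldimethylsilyloxy)hept-2-en-1-yl]tetrahydro-2H-pyran-4-yl]acetate | COC(=O)C[C@@H]1C[C@H](CCc2ccc(OCOC)cc2)O[C@H](c2ccc(OCOC)cc2)[C@H]1[C@H](/C=C/C[C@@H](O[Si](C)(C)C(C)(C)C)CCc1ccc(OCOC)cc1)c1ccc(OCOC)cc1 | intermediate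
20 | methyl (2E)-3-methoxybut-2-enoate | COC(=O)/C=C(\C)OC | starting material
21 | 1,3-dimethoxy-1-(trimethylsilyloxy)buta-1,3-diene (Brassard's diene) | C=C(OC)C=C(OC)O[Si](C)(C)C | intermediate
22 | methyl (2E)-3,5,5-trimethoxyhex-2-enoate | COC(=O)/C=C(\CC(C)(OC)OC)OC | intermediate
23 | (2E)-3,5,5-trimethoxyhex-2-enoic acid | OC(=O)/C=C(\CC(C)(OC)OC)OC | intermediate
24 | (2E)-1-(imidazol-1-yl)-3,5,5-trimethoxyhex-2-en-1-one | O=C(/C=C(\CC(C)(OC)OC)OC)n1ccnc1 | intermediate
25 | methyl (4E)-5,7,7-trimethoxy-3-oxo-2-Q-oct-4-enoate (epimers at C2 of the chain) | COC(=O)C([C@@H]1C[C@H](CCc2ccc(OCOC)cc2)O[C@H](c2ccc(OCOC)cc2)[C@H]1[C@H](/C=C/C[C@@H](O[Si](C)(C)C(C)(C)C)CCc1ccc(OCOC)cc1)c1ccc(OCOC)cc1)C(=O)/C=C(\CC(C)(OC)OC)OC | intermediate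
26 | methyl (4E)-5-methoxy-3,7-dioxo-2-Q-oct-4-enoate (epimers at C2 of the chain) | COC(=O)C([C@@H]1C[C@H](CCc2ccc(OCOC)cc2)O[C@H](c2ccc(OCOC)cc2)[C@H]1[C@H](/C=C/C[C@@H](O[Si](C)(C)C(C)(C)C)CCc1ccc(OCOC)cc1)c1ccc(OCOC)cc1)C(=O)/C=C(\CC(C)=O)OC | intermediate
27 | 1-(2,4-dihydroxy-6-methoxy-3-Q-phenyl)ethan-1-one | COc1cc(O)c([C@@H]2C[C@H](CCc3ccc(OCOC)cc3)O[C@H](c3ccc(OCOC)cc3)[C@H]2[C@H](/C=C/C[C@@H](O[Si](C)(C)C(C)(C)C)CCc2ccc(OCOC)cc2)c2ccc(OCOC)cc2)c(O)c1C(C)=O | intermediate
28 | (2E)-1-(2,4-dihydroxy-6-methoxy-3-Q-phenyl)-3-[4-(methoxymethoxy)phenyl]prop-2-en-1-one | COc1cc(O)c([C@@H]2C[C@H](CCc3ccc(OCOC)cc3)O[C@H](c3ccc(OCOC)cc3)[C@H]2[C@H](/C=C/C[C@@H](O[Si](C)(C)C(C)(C)C)CCc2ccc(OCOC)cc2)c2ccc(OCOC)cc2)c(O)c1C(=O)/C=C/c1ccc(OCOC)cc1 | intermediate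
29 | (2E)-1-{2,4-dihydroxy-3-[(2S,3R,4R,6S)-2-(4-hydroxyphenyl)-6-[2-(4-hydroxyphenyl)ethyl]-3-[(1S,2E,5S)-5-hydroxy-1,7-bis(4-hydroxyphenyl)hept-2-en-1-yl]tetrahydro-2H-pyran-4-yl]-6-methoxyphenyl}-3-(4-hydroxyphenyl)prop-2-en-1-one | COc1cc(O)c([C@@H]2C[C@H](CCc3ccc(O)cc3)O[C@H](c3ccc(O)cc3)[C@H]2[C@H](/C=C/C[C@@H](O)CCc2ccc(O)cc2)c2ccc(O)cc2)c(O)c1C(=O)/C=C/c1ccc(O)cc1 | target

## Step count and least certain steps

Total step count: 23. Longest linear sequence: 14 steps (steps 1, 2, 5, 7, 11, 12, 13, 14, 15, 19, 20, 21, 22, 23).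

**Step 21 (key step, the proposed new method).** Proton transfer may stop at the β-keto ester enolate so that the chain does not close. The acetyl methyl may instead close onto the chain ketone (aldol fold), or methoxide may cleave the β-keto ester by retro-Claisen attack. Fallback with known chemistry, from 26 back to 27: the methyl enol ether of 26 is hydrolysed (0.5 M aq. HCl, THF, 0 °C) to the free triketo ester, methyl 3,5,7-trioxo-2-Q-octanoate F1. KOH in MeOH then effects the established Claisen cyclisation of a 3,5,7-triketo ester to the phloroacetophenone 1-(2,4,6-trihydroxy-3-Q-phenyl)ethan-1-one F2. The unchelated, most acidic 4-hydroxyl is silylated (tBuMe2SiCl, imidazole) to the 4-O-silyl ether F3. MeI and K2CO3 in acetone methylate the less hindered of the two ortho hydroxyls, the one not flanked by the tetrahydropyran, to give the 6-O-methyl 4-O-silyl ether F4. K2CO3 in MeOH removes the aryl silyl ether and returns 27.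

**Step 11.** The enolate carbon is fully substituted and sits next to the C2 aryl group, so allylation may be slow, may go to oxygen, or may lose its branched selectivity.

**Step 14.** Protonation at C4 may show poor facial selectivity, and base may move the double bond out of conjugation. Fallback from 16 back to 18, which sets C4 by equilibration:
- Wittig methoxymethylenation of 16 (Ph3P(CH2OMe)Cl, KN(SiMe3)2) gives the C4 enol ether F5.
- Hydrolysis (oxalic acid, THF/H2O) and equilibration with K2CO3 in MeOH give the equatorial C4 carbaldehyde F6.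
- A second methoxymethylenation gives the homologous enol ether F7, and hydrolysis gives the C4 acetaldehyde F8.
- Pinnick oxidation (NaClO2, NaH2PO4, 2-methylbut-2-ene) gives the C4 acetic acid F9, and Me3SiCHN2 in MeOH gives 18.

**Step 22.** Enolisation of the acetyl group in the phenoxide dianion may be sluggish, with Cannizzaro loss of the aldehyde or flavanone closure competing. Fallback from 27 to 29: MeOCH2Cl and K2CO3 in acetone protect the unchelated 4-hydroxyl to give the 4-O-MOM acetophenone F10. The Claisen–Schmidt condensation with 10 is then that of an ordinary 2'-hydroxyacetophenone and gives the 4'-O-MOM chalcone F11. The conditions of step 23 remove six MOM groups and the silyl ether to give 29.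

## Further compounds

F1 | step 21 | methyl 3,5,7-trioxo-2-Q-octanoate | COC(=O)C([C@@H]1C[C@H](CCc2ccc(OCOC)cc2)O[C@H](c2ccc(OCOC)cc2)[C@H]1[C@H](/C=C/C[C@@H](O[Si](C)(C)C(C)(C)C)CCc1ccc(OCOC)cc1)c1ccc(OCOC)cc1)C(=O)CC(=O)CC(C)=O
F2 | step 21 | 1-(2,4,6-trihydroxy-3-Q-phenyl)ethan-1-one | CC(=O)c1c(O)cc(O)c([C@@H]2C[C@H](CCc3ccc(OCOC)cc3)O[C@H](c3ccc(OCOC)cc3)[C@H]2[C@H](/C=C/C[C@@H](O[Si](C)(C)C(C)(C)C)CCc2ccc(OCOC)cc2)c2ccc(OCOC)cc2)c1O
F3 | step 21 | 1-[4-(tert-butyldimethylsilyloxy)-2,6-dihydroxy-3-Q-phenyl]ethan-1-one | CC(=O)c1c(O)cc(O[Si](C)(C)C(C)(C)C)c([C@@H]2C[C@H](CCc3ccc(OCOC)cc3)O[C@H](c3ccc(OCOC)cc3)[C@H]2[C@H](/C=C/C[C@@H](O[Si](C)(C)C(C)(C)C)CCc2ccc(OCOC)cc2)c2ccc(OCOC)cc2)c1O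
F4 | step 21 | 1-[4-(tert-butyldimethylsilyloxy)-2-hydroxy-6-methoxy-3-Q-phenyl]ethan-1-one | CC(=O)c1c(OC)cc(O[Si](C)(C)C(C)(C)C)c([C@@H]2C[C@H](CCc3ccc(OCOC)cc3)O[C@H](c3ccc(OCOC)cc3)[C@H]2[C@H](/C=C/C[C@@H](O[Si](C)(C)C(C)(C)C)CCc2ccc(OCOC)cc2)c2ccc(OCOC)cc2)c1O
F5 | step 14 | (2S,3S,6S)-4-(methoxymethylidene)-2-ArM-6-(2-ArM-ethyl)-3-[(1S)-1-ArM-prop-2-en-1-yl]tetrahydro-2H-pyran | COC=C1C[C@H](CCc2ccc(OCOC)cc2)O[C@H](c2ccc(OCOC)cc2)[C@H]1[C@H](C=C)c1ccc(OCOC)cc1
F6 | step 14 | (2S,3S,4R,6S)-2-ArM-6-(2-ArM-ethyl)-3-[(1S)-1-ArM-prop-2-en-1-yl]tetrahydro-2H-pyran-4-carbaldehyde | O=C[C@@H]1C[C@H](CCc2ccc(OCOC)cc2)O[C@H](c2ccc(OCOC)cc2)[C@H]1[C@H](C=C)c1ccc(OCOC)cc1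
F7 | step 14 | (2S,3R,4S,6S)-4-(2-methoxyethenyl)-2-ArM-6-(2-ArM-ethyl)-3-[(1S)-1-ArM-prop-2-en-1-yl]tetrahydro-2H-pyran | COC=C[C@@H]1C[C@H](CCc2ccc(OCOC)cc2)O[C@H](c2ccc(OCOC)cc2)[C@H]1[C@H](C=C)c1ccc(OCOC)cc1
F8 | step 14 | 2-[(2S,3R,4S,6S)-2-ArM-6-(2-ArM-ethyl)-3-[(1S)-1-ArM-prop-2-en-1-yl]tetrahydro-2H-pyran-4-yl]acetaldehyde | O=CC[C@@H]1C[C@H](CCc2ccc(OCOC)cc2)O[C@H](c2ccc(OCOC)cc2)[C@H]1[C@H](C=C)c1ccc(OCOC)cc1
F9 | step 14 | 2-[(2S,3R,4S,6S)-2-ArM-6-(2-ArM-ethyl)-3-[(1S)-1-ArM-prop-2-en-1-yl]tetrahydro-2H-pyran-4-yl]acetic acid | OC(=O)C[C@@H]1C[C@H](CCc2ccc(OCOC)cc2)O[C@H](c2ccc(OCOC)cc2)[C@H]1[C@H](C=C)c1ccc(OCOC)cc1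
F10 | step 22 | 1-[2-hydroxy-6-methoxy-4-(methoxymethoxy)-3-Q-phenyl]ethan-1-one | COc1cc(OCOC)c([C@@H]2C[C@H](CCc3ccc(OCOC)cc3)O[C@H](c3ccc(OCOC)cc3)[C@H]2[C@H](/C=C/C[C@@H](O[Si](C)(C)C(C)(C)C)CCc2ccc(OCOC)cc2)c2ccc(OCOC)cc2)c(O)c1C(C)=O
F11 | step 22 | (2E)-1-[2-hydroxy-6-methoxy-4-(methoxymethoxy)-3-Q-phenyl]-3-ArM-prop-2-en-1-one | COc1cc(OCOC)c([C@@H]2C[C@H](CCc3ccc(OCOC)cc3)O[C@H](c3ccc(OCOC)cc3)[C@H]2[C@H](/C=C/C[C@@H](O[Si](C)(C)C(C)(C)C)CCc2ccc(OCOC)cc2)c2ccc(OCOC)cc2)c(O)c1C(=O)/C=C/c1ccc(OCOC)cc1
A1 | alternative 1 | cis-5-(tert-butyldimethylsilyloxy)-7-methoxy-3-[1-ArM-prop-2-en-1-yl]-4-[2-(tert-butyldimethylsilyloxy)-4-ArM-butyl]-3,4-dihydro-2H-chromen-2-one | COc1cc2OC(=O)[C@@H]([C@H](C=C)c3ccc(OCOC)cc3)[C@@H](C[C@H](CCc3ccc(OCOC)cc3)O[Si](C)(C)C(C)(C)C)c2c(O[Si](C)(C)C(C)(C)C)c1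
A2 | alternative 1 | 1-[2,6-bis(tert-butyldimethylsilyloxy)-4-methoxyphenyl]-3-(tert-butyldimethylsilyloxy)-5-ArM-pentyl acetate | COc1cc(O[Si](C)(C)C(C)(C)C)c(C(OC(C)=O)C[C@H](CCc2ccc(OCOC)cc2)O[Si](C)(C)C(C)(C)C)c(O[Si](C)(C)C(C)(C)C)c1
A3 | alternative 1 | 1-(imidazol-1-yl)-3-ArM-pent-4-en-1-one | O=C(C[C@H](C=C)c1ccc(OCOC)cc1)n1ccnc1
A4 | alternative 2 | all-equatorial 4-[2,6-bis(tert-butyldimethylsilyloxy)-4-methoxyphenyl]-2-[4-(tert-butyldimethylsilyloxy)phenyl]-6-{2-[4-(tert-butyldimethylsilyloxy)phenyl]ethyl}-3-{1-[4-(tert-butyldimethylsilyloxy)phenyl]prop-2-en-1-yl}tetrahydro-2H-pyran | COc1cc(O[Si](C)(C)C(C)(C)C)c([C@@H]2C[C@H](CCc3ccc(O[Si](C)(C)C(C)(C)C)cc3)O[C@H](c3ccc(O[Si](C)(C)C(C)(C)C)cc3)[C@H]2[C@H](C=C)c2ccc(O[Si](C)(C)C(C)(C)C)cc2)c(O[Si](C)(C)C(C)(C)C)c1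
A5 | alternative 2 | α-acetoxy ether: 1-{[2-(2,6-bis(tert-butyldimethylsilyloxy)-4-methoxyphenyl)methylidene-substituted 1,3-diaryl-pent-4-enyl]oxy}-3-[4-(tert-butyldimethylsilyloxy)phenyl]propyl acetate | CC(=O)OC(CCc1ccc(O[Si](C)(C)C(C)(C)C)cc1)O[C@H](c1ccc(O[Si](C)(C)C(C)(C)C)cc1)[C@H](C(=C)c1c(O[Si](C)(C)C(C)(C)C)cc(OC)cc1O[Si](C)(C)C(C)(C)C)[C@H](C=C)c1ccc(O[Si](C)(C)C(C)(C)C)cc1
A6 | alternative 3 | all-equatorial 2-[2-ArM-6-(2-ArM-ethyl)-3-(1-ArM-prop-2-en-1-yl)tetrahydro-2H-pyran-4-yl]-5-methoxy-1,3-phenylene diacetate | COc1cc(OC(C)=O)c([C@@H]2C[C@H](CCc3ccc(OCOC)cc3)O[C@H](c3ccc(OCOC)cc3)[C@H]2[C@H](C=C)c2ccc(OCOC)cc2)c(OC(C)=O)c1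
A7 | alternative 3 | 2-[(1E)-1,7-bis(ArM)-5-(triethylsilyloxy)hept-1-en-3-yl]-5-methoxy-1,3-phenylene diacetate | COc1cc(OC(C)=O)c([C@@H](/C=C/c2ccc(OCOC)cc2)C[C@H](CCc2ccc(OCOC)cc2)O[Si](CC)(CC)CC)c(OC(C)=O)c1
A8 | alternative 3 | racemic 1-[4-(methoxymethoxy)phenyl]prop-2-en-1-ol | C=CC(O)c1ccc(OCOC)cc1
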